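Locants used throughout are those of the cembrane skeleton. The ring is C1–C14. C1 carries the isopropylidene carbon C15 (methyls C16, C17). C2 and C9 are the ketones. C3–C4 is the epoxide, with methyl C18 on C4. C8 carries methyl C19. C12 carries methyl C20 and the acetate. In these locants the target 23 is (3R,4S,8S,12R) with a trans epoxide. Systematically it is (1R,6R,10S,14S)-6,10,14-trimethyl-2,9-dioxo-3-(propan-2-ylidene)-15-oxabicyclo[12.1.0]pentadecan-6-yl acetate.

## The problem

The target 23 is a cembrane diterpenoid: a 14-membered carbocycle whose only stereocentres are the trans epoxide (C3, C4), the methine C8 and the acetoxy carbon C12. These three elements are 1,5-related across a flexible ring (C4/C8 and C8/C12) and cannot control one another, so each has to come from the chiral pool or from a reagent-controlled step. The hard questions are therefore where to close the ring and how to make the array C15=C1–C2(=O)–C3(O)C4. That array is a fully substituted, cross-conjugated α-isopropylidene ketone next to an α,β-epoxy ketone. Metathesis cannot make it, and it tolerates neither strong acid (epoxide, tertiary acetate), nor strong base (deconjugation of the enone, epimerisation of C8 next to the C9 ketone), nor electron-transfer reduction. The acetate cannot be put on late, because a free C12 hydroxyl lies 1,4 to the C9 ketone and would close to a five-membered hemiketal. The feature that opens the problem is that C2, C1 and C15 are the dehydrated aldol of a C2 acyl group with acetone, which is the retron of a 5,5-dimethyl-4,5-dihydroisoxazole ring (N=C2–C1–C15–O) fused to the carbocycle at C1–C2. The dipolarophile this ring needs, C1=C15, is the unmodified 4-methylpent-3-enyl terminus of linalool, whose carbinol carbon is C12 with its methyl and oxygen (C10–C17 and C20 are linalool atom for atom), and C2–C9 with C18 and C19 is the geraniol skeleton. One cycloaddition can therefore close the 14-membered ring at C1–C2 and at the same stroke put C2 at the ketone level and an oxygen on C15, from which the tetrasubstituted alkene is then drawn.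

## Retrosynthesis

**23 ⇒ 21 ⇒ 19 (no skeletal bond cut).** The C1=C15 double bond is traced to the tertiary aldol 21, and the aldol to the fused isoxazoline 19 by N–O scission and hydrolysis. This is preferred to a β,γ-unsaturated or allylic-alcohol precursor because the elimination is regiochemically fixed: C3 is an epoxide carbon, so the only acidic hydrogen next to C2 is on C1. The forward steps must cleave N–O without opening the epoxide and eliminate without retro-aldol.

**19 ⇒ 18 ⇒ 16 (cut C1–C2 and O–C15).** This is the key disconnection: an intramolecular nitrile oxide–alkene cycloaddition of 18, made from oxime 16. Against cuts at C2–C3, C9–C10 or any CH2–CH2 bond, C1–C2 is the only ring bond whose formation can also create the C2/C15 oxidation pattern. It also needs no prior functionalisation of the alkene. The precursor 16 is an open chain with all four stereocentres already set; the product 19 holds the complete skeleton. The forward reaction must deliver the C2–C1/O–C15 regiochemistry and cyclisation rather than dimerisation.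

**16 ⇒ 15 ⇒ 14 ⇒ 13 (cut the two epoxide C–O bonds).** The oxime comes from epoxy aldehyde 15, this from epoxy alcohol 14, and 14 from the (E)-allylic alcohol 13 by Sharpless epoxidation. Epoxidising before ring closure puts the step on a geraniol-type allylic alcohol, where reagent control is most reliable. It also removes C3=C4 as a competing π-bond in the key step. A late epoxidation of a macrocyclic dienone would have neither a directing group nor a reliable catalyst.

**13 ⇒ 12 ⇒ 8 + 10, through 11 (cut C9–C10).** This divides the chain into two C10 halves, each the skeleton of a commercial monoterpene alcohol. A cut at C8–C9 would make the stereocentre C8 a nucleophile. A cut at C10–C11 or C11–C12 would break up the linalool unit or its stereocentre. The forward step is an acyl–alkyl coupling of thioester 8 with the anti-Markovnikov alkylborane 11 from linalyl acetate 10. It must form the ketone directly, tolerate the acetate and not enolise C8.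

**10 ⇒ 9 (cut the acetyl C–O bond).** C12 with its methyl and oxygen is taken from (R)-linalool 9. The acetate is installed first, where tertiary acetylation is simple, and it then serves as the protecting group up to the target.

**8 ⇒ 6 ⇒ 4 ⇒ 3 ⇒ 2 ⇒ 1 (no C–C bond cut).** The C2–C9 half is geraniol 1 after three changes: protection (2), E-selective allylic oxidation of the terminal methyl, which becomes C9 (3), and hydroxyl-directed asymmetric hydrogenation, which sets C8 (4). Oxidation to acid 6 and conversion to thioester 8 follow. This is shorter than any assembly of the chain from smaller chiral fragments.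

## Roads not taken

**Alternative 1:** (the obvious one) ring-closing metathesis at C10=C11. The acyclic diene A1 (vinyl ketone at C9, the native vinyl group of the linalool unit at C11) would be closed with the second-generation Grubbs catalyst RuCl2(=CHPh)(PCy3)(H2IMes) to the macrocyclic enone A2, and the new alkene reduced with a copper hydride. The chosen plan is better for three reasons.
- Metathesis only closes the ring. The hard array C15=C1–C2(=O)–C3–C4 would have to be built beforehand by separate intermolecular steps and carried through A1.
- The C11 terminus sits on the fully substituted C12 and is a slow partner for an electron-poor vinyl ketone.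
- The alkene of A2 is not in the target, and its removal must distinguish three reducible units (two enones and an epoxy ketone).

**Alternative 2:** cut C1–C2 as acylium plus alkene. The (E)-enoyl chloride A3 would be cyclised with SnCl4 onto the prenyl terminus and, after loss of HCl, give the cross-conjugated dienone A4, which would be epoxidised at C3=C4 last. The ring closure is attractive, but the chosen plan is better on two counts.
- A strong Lewis acid is incompatible with an epoxide and puts the tertiary acetate at risk of ionisation.
- The epoxide would have to be set at the end on A4, choosing between two enone double bonds and setting 3R,4S on a β,β-disubstituted enone with no directing hydroxyl and only remote stereocentres. The chosen route sets it by reagent control on an allylic alcohol and closes the ring under neutral conditions.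

**Alternative 3:** ring contraction by [2,3]-Wittig rearrangement. A 17-membered propargylic allylic ether A5 (oxygen linking C2 and C16) would be deprotonated at C2 and contract to the 14-membered propargylic alcohol A6, with a prop-1-en-2-yl group on C1. This uses the same temporary-ring idea as the chosen plan, but it costs more.
- The strong base forces masking of the C9 ketone and replacement of the acetate (in A5 a dioxolane and a silyl ether).
- C16 must first be oxidised and etherified.
- After contraction the C18 methyl must still be added to the alkyne, followed by directed epoxidation, oxidation, double-bond isomerisation and protecting-group changes.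
- The isoxazoline route uses the linalool alkene as it comes, needs no strong base and is several steps shorter.

Key step: step 12

Assumption: (R)-(−)-linalool of high enantiomeric purity is taken as commercially available, and Ru(OAc)2[(S)-BINAP] is taken to hydrogenate 3 with the same facial preference relative to the C=C–CH2OH unit as it shows with geraniol, which gives (S)-4; were the sense opposite, the (R)-ligand would be used.

## Steps

Step 1
Reactants: 1 geraniol [(2E)-3,7-dimethylocta-2,6-dien-1-ol]
Product: 2 tert-butyl{[(2E)-3,7-dimethylocta-2,6-dien-1-yl]oxy}dimethylsilane (geranyl TBS ether)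
Conditions: TBSCl, imidazole, DMF, 0 °C → rt
Reagents that add atoms: tert-butyldimethylsilyl chloride, CC(C)(C)[Si](C)(C)Cl
Why: Routine silylation of a primary allylic alcohol; a silyl ether is used instead of the commercial acetate because an allylic acetate would ionise under the zerovalent palladium catalyst of step 7 and would later have to be told apart from the C12 acetate.

Step 2
Reactants: 2 geranyl TBS ether
Product: 3 (2E,6E)-8-[(tert-butyldimethylsilyl)oxy]-2,6-dimethylocta-2,6-dien-1-ol
Conditions: SeO2 (0.3 equiv), t-BuOOH (3 equiv), CH2Cl2, 0 °C → rt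
Reagents that add atoms: tert-butyl hydroperoxide, CC(C)(C)OO
Why: Catalytic SeO2 allylic oxidation (ene reaction, then [2,3]-sigmatropic shift) is E-selective for a terminal methyl of a gem-dimethyl alkene; the other alkene is deactivated by its allylic oxygen, as is established for geranyl esters and ethers.

Step 3
Reactants: 3 (2E,6E)-8-[(tert-butyldimethylsilyl)oxy]-2,6-dimethylocta-2,6-dien-1-ol
Product: 4 (2S,6E)-8-[(tert-butyldimethylsilyl)oxy]-2,6-dimethyloct-6-en-1-ol
Conditions: Ru(OAc)2[(S)-BINAP] (1 mol %), H2 (50 atm), MeOH, rt
Reagents that add atoms: none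
Why: Hydroxyl-directed asymmetric hydrogenation of an allylic alcohol (Noyori type): only the alkene that can chelate ruthenium through the free OH is reduced and the silyloxy-substituted alkene is left; the ligand sets the new centre (C8 of the target) as S.

Step 4
Reactants: 4 (2S,6E)-8-[(tert-butyldimethylsilyl)oxy]-2,6-dimethyloct-6-en-1-ol
Product: 6 (2S,6E)-8-[(tert-butyldimethylsilyl)oxy]-2,6-dimethyloct-6-enoic acid, via aldehyde 5 (not isolated)
Conditions: TEMPO (0.2 equiv), PhI(OAc)2 (2.2 equiv), MeCN/H2O 1:1, rt
Reagents that add atoms: water, O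
Why: Oxoammonium oxidation takes the primary alcohol through aldehyde 5 and its hydrate to the acid under near-neutral conditions that should not epimerise the α-methyl centre or touch the alkene and silyl ether.

Step 5
Reactants: 6 (2S,6E)-8-[(tert-butyldimethylsilyl)oxy]-2,6-dimethyloct-6-enoic acid
Product: 8 S-phenyl (2S,6E)-8-[(tert-butyldimethylsilyl)oxy]-2,6-dimethyloct-6-enethioate, via acid chloride 7 (not isolated)
Conditions: 1-chloro-N,N,2-trimethylprop-1-en-1-amine (Ghosez reagent), CH2Cl2, 0 °C; then PhSH, pyridine, 0 °C
Reagents that add atoms: benzenethiol, Sc1ccccc1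
Why: Acid chloride formation with the Ghosez reagent is neutral (no HCl, so the silyl ether is safe), and acylation of the thiol with pyridine at 0 °C is a standard thioester synthesis in which ketene formation from an α-methyl acid chloride is negligible.

Step 6
Reactants: 9 (R)-(−)-linalool [(3R)-3,7-dimethylocta-1,6-dien-3-ol]
Product: 10 (R)-linalyl acetate [(3R)-3,7-dimethylocta-1,6-dien-3-yl acetate]
Conditions: Ac2O, Et3N, DMAP (0.2 equiv), CH2Cl2, rt
Reagents that add atoms: acetic anhydride, CC(=O)OC(C)=O
Why: DMAP-catalysed acetylation of the tertiary allylic alcohol under basic conditions, so no ionisation and no allylic transposition; the C12 stereocentre and the acetate of the target are thus taken from the chiral pool at the outset.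

Step 7
Reactants: 10 (R)-linalyl acetate; 8 S-phenyl (2S,6E)-8-[(tert-butyldimethylsilyl)oxy]-2,6-dimethyloct-6-enethioate
Product: 12 (6R,10S,14E)-16-[(tert-butyldimethylsilyl)oxy]-2,6,10,14-tetramethyl-9-oxohexadeca-2,14-dien-6-yl acetate, via alkylborane 11 (not isolated)
Conditions: 10, 9-BBN (1.1 equiv), THF, 0 °C → rt; then 8, Pd(PPh3)4 (5 mol %), CuTC (Cu(O2C-2-thienyl), 1.5 equiv), Cs2CO3, THF, 45 °C
Reagents that add atoms: none
Why: 9-BBN hydroborates the monosubstituted vinyl group with anti-Markovnikov selectivity and leaves the trisubstituted alkene; Liebeskind–Srogl coupling of the B-alkyl-9-BBN with the S-phenyl thioester then forms C9–C10 and the ketone directly. The acetate, the silyl ether and the C8 centre next to the acyl group should survive because no strongly basic or nucleophilic carbon reagent is involved.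

Step 8
Reactants: 12 (6R,10S,14E)-16-[(tert-butyldimethylsilyl)oxy]-2,6,10,14-tetramethyl-9-oxohexadeca-2,14-dien-6-yl acetate
Product: 13 (6R,10S,14E)-16-hydroxy-2,6,10,14-tetramethyl-9-oxohexadeca-2,14-dien-6-yl acetate
Conditions: HF·pyridine, pyridine, THF, 0 °C → rt
Reagents that add atoms: none
Why: Buffered fluoride cleaves the primary allylic silyl ether; the tertiary acetate, the ketone and both alkenes are inert, and no epoxide is yet present.

Step 9
Reactants: 13 (6R,10S,14E)-16-hydroxy-2,6,10,14-tetramethyl-9-oxohexadeca-2,14-dien-6-yl acetate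
Product: 14 (6R,10S)-13-[(2S,3S)-3-(hydroxymethyl)-2-methyloxiran-2-yl]-2,6,10-trimethyl-9-oxotridec-2-en-6-yl acetate
Conditions: Ti(OiPr)4 (10 mol %), L-(+)-diethyl tartrate (12 mol %), t-BuOOH (2 equiv), 4 Å MS, CH2Cl2, −20 °C
Reagents that add atoms: tert-butyl hydroperoxide, CC(C)(C)OO
Why: Sharpless asymmetric epoxidation touches only the allylic alcohol alkene; with L-(+)-tartrate an (E)-3-methylalk-2-en-1-ol gives the (2S,3S)-epoxy alcohol (the geraniol case), which is 3R,4S of the target once C2 is a carbonyl. Reagent control overrides the remote C8 and C12 centres.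

Step 10
Reactants: 14 (6R,10S)-13-[(2S,3S)-3-(hydroxymethyl)-2-methyloxiran-2-yl]-2,6,10-trimethyl-9-oxotridec-2-en-6-yl acetate
Product: 15 (6R,10S)-13-[(2S,3R)-3-formyl-2-methyloxiran-2-yl]-2,6,10-trimethyl-9-oxotridec-2-en-6-yl acetate
Conditions: Dess–Martin periodinane, pyridine, CH2Cl2, 0 °C → rt
Reagents that add atoms: none
Why: Buffered Dess–Martin oxidation of a 2,3-epoxy alcohol to the epoxy aldehyde is routine; the descriptor change at the epoxide CH is a priority change only, and the aldehyde is used at once.

Step 11
Reactants: 15 (6R,10S)-13-[(2S,3R)-3-formyl-2-methyloxiran-2-yl]-2,6,10-trimethyl-9-oxotridec-2-en-6-yl acetate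
Product: 16 (6R,10S)-13-{(2S,3S)-3-[(hydroxyimino)methyl]-2-methyloxiran-2-yl}-2,6,10-trimethyl-9-oxotridec-2-en-6-yl acetate (oxime E/Z mixture)
Conditions: NH2OH·HCl (1.05 equiv), pyridine, EtOH, 0 °C
Reagents that add atoms: hydroxylamine hydrochloride, NO.Cl
Why: Oxime formation at the aldehyde is much faster than at the α-branched C9 ketone, so one equivalent at 0 °C should give the aldoxime only; the predominant (E)-aldoxime holds its OH away from the epoxide, which stays closed under pyridine buffering.

Step 12
Reactants: 16 (6R,10S)-13-{(2S,3S)-3-[(hydroxyimino)methyl]-2-methyloxiran-2-yl}-2,6,10-trimethyl-9-oxotridec-2-en-6-yl acetate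
Product: 19 isoxazoline-fused 14-membered carbocycle (C2=N and C15–O of a 5,5-dimethyl-4,5-dihydroisoxazole fused at C1–C2; C1 epimers), via hydroximoyl chloride 17 (not isolated), via nitrile oxide 18 (not isolated)
Conditions: NCS (1.05 equiv), pyridine (cat.), DMF, rt; then dilution with toluene to 1 mM and Et3N (1.5 equiv) by syringe pump over 24 h, 50 °C
Reagents that add atoms: none
Why: NCS chlorinates the aldoxime to 17, slow addition of Et3N releases the nitrile oxide 18 at a low stationary concentration, and 18 adds across its only alkene, the C1=C15 prenyl terminus, in a concerted [3+2] cycloaddition (intramolecular nitrile oxide–alkene cycloaddition). The closest known reaction type is the macrocyclic version of this cycloaddition, in which ω-alkenyl nitrile oxides give 12- to 16-membered carbocycles carrying an isoxazoline that is later opened to the aldol. Two rings form: the isoxazoline by the cycloaddition itself, and the 14-membered carbocycle in the fused (exo) mode, the nitrile oxide carbon C2 bonding to the proximal alkene carbon C1. The regiochemistry needed (C2–C1, O–C15) is the inherent one for a trisubstituted alkene, oxygen going to the more substituted carbon and carbon to the less hindered one, and the reverse mode would also need a bridged 15-membered ring. The one new stereocentre, C1, is not controlled and need not be, because it becomes sp2 in step 14; the four stereocentres of the target are already present and are not touched under these neutral conditions. Chemoselectivity is built into the substrate: C3=C4 is already an epoxide, so there is no second dipolarophile, and ketone and acetate do not react with nitrile oxides. The selectivity that has to be won is cyclisation over dimerisation to the furoxan; it rests on high dilution with slow base addition and on the α-branched nitrile oxide (an epoxide carbon next to the fully substituted C4), which should slow the bimolecular dimerisation more than the intramolecular addition. The precursor is an open chain, and the product contains the whole ring system with C2 and C15 at the oxidation levels needed for the enone.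

Step 13
Reactants: 19 isoxazoline-fused 14-membered carbocycle
Product: 21 aldol: (1R,6R,10S,14S)-3-(2-hydroxypropan-2-yl)-6,10,14-trimethyl-2,9-dioxo-15-oxabicyclo[12.1.0]pentadecan-6-yl acetate (C3 epimers; C3 is C1 in cembrane locants), via β-hydroxy imine 20 (not isolated)
Conditions: Raney Ni, H2 (1 atm), B(OH)3 (4 equiv), MeOH/H2O 5:1, rt
Reagents that add atoms: water, O
Why: Hydrogenolysis of the weak N–O bond and boric-acid-buffered hydrolysis of imine 20 is the standard unmasking of an isoxazoline to an aldol. The substrate has no C=C, and N–O scission at 1 atm and room temperature is expected to outpace hydrogenolysis of the epoxide if the reaction is stopped when 19 is consumed.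

Step 14
Reactants: 21 aldol
Product: 23 CNP0229580.1 [(1R,6R,10S,14S)-6,10,14-trimethyl-2,9-dioxo-3-(propan-2-ylidene)-15-oxabicyclo[12.1.0]pentadecan-6-yl acetate], via tertiary mesylate 22 (not isolated)
Conditions: MsCl (3 equiv), Et3N (6 equiv), CH2Cl2, 0 °C → rt
Reagents that add atoms: none
Why: Mesylation of the tertiary aldol hydroxyl followed by E1cB elimination; C3 is an epoxide carbon, so the only acidic hydrogen next to the C2 carbonyl is on C1. The double bond is therefore expected to form as the conjugated C1=C15 isopropylidene, which removes the uncontrolled C1 centre, and the amine base is too weak to epimerise C8 or open the epoxide.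

## Compound list

1 | geraniol, (2E)-3,7-dimethylocta-2,6-dien-1-ol | CC(C)=CCC/C(C)=C/CO | starting material
2 | tert-butyl{[(2E)-3,7-dimethylocta-2,6-dien-1-yl]oxy}dimethylsilane | CC(C)=CCC/C(C)=C/CO[Si](C)(C)C(C)(C)C | intermediate
3 | (2E,6E)-8-[(tert-butyldimethylsilyl)oxy]-2,6-dimethylocta-2,6-dien-1-ol | OC/C(C)=C/CC/C(C)=C/CO[Si](C)(C)C(C)(C)C | intermediate
4 | (2S,6E)-8-[(tert-butyldimethylsilyl)oxy]-2,6-dimethyloct-6-en-1-ol | OC[C@@H](C)CCC/C(C)=C/CO[Si](C)(C)C(C)(C)C | intermediate
5 | (2S,6E)-8-[(tert-butyldimethylsilyl)oxy]-2,6-dimethyloct-6-enal (not isolated) | O=C[C@@H](C)CCC/C(C)=C/CO[Si](C)(C)C(C)(C)C | intermediate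
6 | (2S,6E)-8-[(tert-butyldimethylsilyl)oxy]-2,6-dimethyloct-6-enoic acid | OC(=O)[C@@H](C)CCC/C(C)=C/CO[Si](C)(C)C(C)(C)C | intermediate
7 | (2S,6E)-8-[(tert-butyldimethylsilyl)oxy]-2,6-dimethyloct-6-enoyl chloride (not isolated) | ClC(=O)[C@@H](C)CCC/C(C)=C/CO[Si](C)(C)C(C)(C)C | intermediate
8 | S-phenyl (2S,6E)-8-[(tert-butyldimethylsilyl)oxy]-2,6-dimethyloct-6-enethioate | O=C(Sc1ccccc1)[C@@H](C)CCC/C(C)=C/CO[Si](C)(C)C(C)(C)C | intermediate
9 | (R)-(−)-linalool, (3R)-3,7-dimethylocta-1,6-dien-3-ol | C=C[C@](C)(O)CCC=C(C)C | starting material
10 | (R)-linalyl acetate, (3R)-3,7-dimethylocta-1,6-dien-3-yl acetate | C=C[C@](C)(OC(C)=O)CCC=C(C)C | intermediate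
11 | (3S)-1-(9-borabicyclo[3.3.1]nonan-9-yl)-3,7-dimethyloct-6-en-3-yl acetate (not isolated; same spatial arrangement as 10, descriptor changed by priority only) | CC(=O)O[C@@](CCC=C(C)C)(C)CCB1C2CCCC1CCC2 | intermediate
12 | (6R,10S,14E)-16-[(tert-butyldimethylsilyl)oxy]-2,6,10,14-tetramethyl-9-oxohexadeca-2,14-dien-6-yl acetate | CC(=O)O[C@@](CCC=C(C)C)(C)CCC(=O)[C@@H](C)CCC/C(C)=C/CO[Si](C)(C)C(C)(C)C | intermediate
13 | (6R,10S,14E)-16-hydroxy-2,6,10,14-tetramethyl-9-oxohexadeca-2,14-dien-6-yl acetate | CC(=O)O[C@@](CCC=C(C)C)(C)CCC(=O)[C@@H](C)CCC/C(C)=C/CO | intermediate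
14 | (6R,10S)-13-[(2S,3S)-3-(hydroxymethyl)-2-methyloxiran-2-yl]-2,6,10-trimethyl-9-oxotridec-2-en-6-yl acetate | CC(=O)O[C@@](CCC=C(C)C)(C)CCC(=O)[C@@H](C)CCC[C@]1(C)O[C@H]1CO | intermediate
15 | (6R,10S)-13-[(2S,3R)-3-formyl-2-methyloxiran-2-yl]-2,6,10-trimethyl-9-oxotridec-2-en-6-yl acetate | CC(=O)O[C@@](CCC=C(C)C)(C)CCC(=O)[C@@H](C)CCC[C@]1(C)O[C@H]1C=O | intermediate
16 | (6R,10S)-13-{(2S,3S)-3-[(hydroxyimino)methyl]-2-methyloxiran-2-yl}-2,6,10-trimethyl-9-oxotridec-2-en-6-yl acetate | CC(=O)O[C@@](CCC=C(C)C)(C)CCC(=O)[C@@H](C)CCC[C@]1(C)O[C@H]1C=NO | intermediate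
17 | hydroximoyl chloride of 16, C2 as C(Cl)=NOH (not isolated) | CC(=O)O[C@@](CCC=C(C)C)(C)CCC(=O)[C@@H](C)CCC[C@]1(C)O[C@H]1C(Cl)=NO | intermediate
18 | nitrile oxide, C2 as C≡N–O (not isolated) | CC(=O)O[C@@](CCC=C(C)C)(C)CCC(=O)[C@@H](C)CCC[C@]1(C)O[C@H]1C#[N+][O-] | intermediate
19 | isoxazoline-fused 14-membered carbocycle: C2 is C=N and C1 (H, epimer mixture) is C4 of a 5,5-dimethyl-4,5-dihydroisoxazole with O on C15; epoxide, C8 methyl, C9 ketone and C12 acetate as in 23 | CC(=O)O[C@@]1(C)CCC(=O)[C@@H](C)CCC[C@]2(C)O[C@H]2C3=NOC(C)(C)C3CC1 | intermediate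
20 | β-hydroxy imine: 21 with C2=NH (not isolated) | CC(=O)O[C@@]1(C)CCC(=O)[C@@H](C)CCC[C@]2(C)O[C@H]2C(=N)C(C(C)(C)O)CC1 | intermediate
21 | (1R,6R,10S,14S)-3-(2-hydroxypropan-2-yl)-6,10,14-trimethyl-2,9-dioxo-15-oxabicyclo[12.1.0]pentadecan-6-yl acetate (C3 epimers) | CC(=O)O[C@@]1(C)CCC(=O)[C@@H](C)CCC[C@]2(C)O[C@H]2C(=O)C(C(C)(C)O)CC1 | intermediate
22 | methanesulfonate of the tertiary hydroxyl of 21 (not isolated) | CC(=O)O[C@@]1(C)CCC(=O)[C@@H](C)CCC[C@]2(C)O[C@H]2C(=O)C(C(C)(C)OS(C)(=O)=O)CC1 | intermediate
23 | CNP0229580.1, (1R,6R,10S,14S)-6,10,14-trimethyl-2,9-dioxo-3-(propan-2-ylidene)-15-oxabicyclo[12.1.0]pentadecan-6-yl acetate | CC(=O)O[C@@]1(C)CCC(=O)[C@@H](C)CCC[C@]2(C)O[C@H]2C(=O)C(=C(C)C)CC1 | target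

## Step count and least certain steps

Total: 14 steps. Longest linear sequence: 13 steps (geraniol 1 to 23, steps 1–5 and 7–14). Step 6 is the one-step side branch from linalool.

**Step 12 (key step).** The most likely failure is bimolecular dimerisation of the nitrile oxide to furoxans, or oligomerisation, outrunning the ring closure. An unactivated trisubstituted alkene is a slow dipolarophile and the ring is large.

The fallback sets out from epoxy aldehyde 15 and closes the same bond by a Lewis-acid-promoted carbonyl-ene reaction (Me2AlCl, CH2Cl2, −78 °C, high dilution). The C1=C15 alkene attacks the aldehyde through C1 and gives up a methyl hydrogen, forming the macrocyclic homoallylic alcohol F1. Dess–Martin oxidation gives the β,γ-unsaturated epoxy ketone F2. Catalytic DBU at 0 °C moves the double bond into conjugation, and the route is rejoined at 23.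

**Step 13.** The most likely failure is over-reduction, that is reductive opening of the epoxide once it lies next to C=N or C=O. Retro-aldol loss of acetone during the hydrolysis is the second risk. Mo(CO)6 in wet MeCN would be the first change of conditions.

The fallback gives up the isoxazoline as the carbonyl mask and closes the ring at the alcohol oxidation level with divalent chromium, so that no reductive unmasking next to the epoxide is needed. It sets out from 12.
- SeO2/t-BuOOH oxidises the (E)-methyl group of the prenyl terminus to the allylic alcohol F3.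
- CBr4/PPh3 gives the allylic bromide F4.
- HF·pyridine frees the C2 alcohol F5.
- Sharpless epoxidation as in step 9 gives the epoxy alcohol F6.
- Dess–Martin oxidation gives the bromo epoxy aldehyde F7.
- CrCl2 in THF at high dilution (Nozaki–Hiyama allylation, bond formation at the γ-carbon C1) closes the ring to the homoallylic alcohol F1.

F1 is then taken through F2 as described for step 12, and the route is rejoined at 23.

**Step 7.** The most likely failures are slow transfer of the primary alkyl group from boron to palladium (with protodeboronation or β-hydride loss) and erosion of the C8 centre by the carbonate base.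

The fallback sets out from 10. Hydroboration as before gives 11, which is oxidised with trimethylamine N-oxide (neutral, to avoid migration of the acetyl group) to the primary alcohol F8. I2/PPh3/imidazole gives the iodide F9. Zn dust with LiCl in THF gives the alkylzinc iodide F10. Fukuyama coupling with 8 (PdCl2(PPh3)2 cat., toluene, rt) returns to the route at 12.

**Step 3.** The most likely failure is lower or opposite enantioface selection than the geraniol model predicts, because here the methyl group sits on the carbinol-bearing alkene carbon.

The fallback sets out from 3. MnO2 gives the enal F11, and NaClO2/NaH2PO4/2-methylbut-2-ene gives the (E)-2-methylalk-2-enoic acid F12. Asymmetric hydrogenation at the acid stage with Ru(OAc)2(BINAP) (the tiglic acid substrate class, ligand enantiomer chosen for the S product) gives 6 directly. The route is rejoined at 6, and step 4 is no longer needed.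

## Further compounds

F1 | step 12 | homoallylic alcohol: 23 with C2 as CH–OH and C1 as CH bearing prop-1-en-2-yl (C1/C2 epimers) | CC(=O)O[C@@]1(C)CCC(=O)[C@@H](C)CCC[C@]2(C)O[C@H]2C(O)C(C(C)=C)CC1
F2 | step 12 | β,γ-unsaturated epoxy ketone: 23 with C1 as CH bearing prop-1-en-2-yl (C1 epimers) | CC(=O)O[C@@]1(C)CCC(=O)[C@@H](C)CCC[C@]2(C)O[C@H]2C(=O)C(C(C)=C)CC1
F3 | step 13 | (2E,6R,10S,14E)-16-[(tert-butyldimethylsilyl)oxy]-1-hydroxy-2,6,10,14-tetramethyl-9-oxohexadeca-2,14-dien-6-yl acetate | CC(=O)O[C@@](CC/C=C(\C)CO)(C)CCC(=O)[C@@H](C)CCC/C(C)=C/CO[Si](C)(C)C(C)(C)C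
F4 | step 13 | (2E,6R,10S,14E)-1-bromo-16-[(tert-butyldimethylsilyl)oxy]-2,6,10,14-tetramethyl-9-oxohexadeca-2,14-dien-6-yl acetate | CC(=O)O[C@@](CC/C=C(\C)CBr)(C)CCC(=O)[C@@H](C)CCC/C(C)=C/CO[Si](C)(C)C(C)(C)C
F5 | step 13 | (2E,6R,10S,14E)-1-bromo-16-hydroxy-2,6,10,14-tetramethyl-9-oxohexadeca-2,14-dien-6-yl acetate | CC(=O)O[C@@](CC/C=C(\C)CBr)(C)CCC(=O)[C@@H](C)CCC/C(C)=C/CO
F6 | step 13 | (2E,6R,10S)-1-bromo-13-[(2S,3S)-3-(hydroxymethyl)-2-methyloxiran-2-yl]-2,6,10-trimethyl-9-oxotridec-2-en-6-yl acetate | CC(=O)O[C@@](CC/C=C(\C)CBr)(C)CCC(=O)[C@@H](C)CCC[C@]1(C)O[C@H]1CO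
F7 | step 13 | (2E,6R,10S)-1-bromo-13-[(2S,3R)-3-formyl-2-methyloxiran-2-yl]-2,6,10-trimethyl-9-oxotridec-2-en-6-yl acetate | CC(=O)O[C@@](CC/C=C(\C)CBr)(C)CCC(=O)[C@@H](C)CCC[C@]1(C)O[C@H]1C=O
F8 | step 7 | (3R)-1-hydroxy-3,7-dimethyloct-6-en-3-yl acetate | CC(=O)O[C@@](CCC=C(C)C)(C)CCO
F9 | step 7 | (3R)-1-iodo-3,7-dimethyloct-6-en-3-yl acetate | CC(=O)O[C@@](CCC=C(C)C)(C)CCI
F10 | step 7 | [(3R)-3-acetoxy-3,7-dimethyloct-6-en-1-yl]zinc iodide | CC(=O)O[C@@](CCC=C(C)C)(C)CC[Zn]I
F11 | step 3 | (2E,6E)-8-[(tert-butyldimethylsilyl)oxy]-2,6-dimethylocta-2,6-dienal | O=C/C(C)=C/CC/C(C)=C/CO[Si](C)(C)C(C)(C)C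
F12 | step 3 | (2E,6E)-8-[(tert-butyldimethylsilyl)oxy]-2,6-dimethylocta-2,6-dienoic acid | OC(=O)/C(C)=C/CC/C(C)=C/CO[Si](C)(C)C(C)(C)C
A1 | alternative 1 | acyclic metathesis diene: vinyl ketone at C9 and vinyl group on C12, with the complete C15=C1–C2(=O)–C3–C4 epoxy enone | C=CC(=O)[C@@H](C)CCC[C@]1(C)O[C@H]1C(=O)C(=C(C)C)CC[C@@](C)(OC(C)=O)C=C
A2 | alternative 1 | macrocyclic (10E)-enone: 23 with a C10=C11 double bond | CC(=O)O[C@@]1(C)/C=C/C(=O)[C@@H](C)CCC[C@]2(C)O[C@H]2C(=O)C(=C(C)C)CC1
A3 | alternative 2 | (2E,7S,11R)-11-acetoxy-3,7,11,15-tetramethyl-8-oxohexadeca-2,14-dienoyl chloride | CC(=O)O[C@@](CCC=C(C)C)(C)CCC(=O)[C@@H](C)CCC/C(C)=C/C(Cl)=O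
A4 | alternative 2 | cross-conjugated macrocyclic dienone: 23 with a C3=C4 (E) double bond in place of the epoxide | CC(=O)O[C@@]1(C)CCC(=O)[C@@H](C)CCC/C(C)=C/C(=O)C(=C(C)C)CC1
A5 | alternative 3 | 17-membered propargylic allylic ether (O between C2 and C16; C3≡C4; C9 as 1,3-dioxolane; C12 triethylsilyl ether) | C1C#CCCC[C@H](C)C2(OCCO2)CC[C@](C)(O[Si](CC)(CC)CC)CC/C=C(\C)CO1
A6 | alternative 3 | 14-membered propargylic alcohol from ring contraction (C2–OH, prop-1-en-2-yl on C1, C3≡C4; C9 as 1,3-dioxolane; C12 triethylsilyl ether) | OC1C#CCCC[C@H](C)C2(OCCO2)CC[C@](C)(O[Si](CC)(CC)CC)CCC1C(C)=C
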